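Slowness is what the winter run of Imd with Ptn shows, and I take from it a clock for the next flask.

| flask | Imd | Ptn | remark | time |
|---|---|---|---|---|
| winter | 0.064 M | 0.065 M | run made earlier |  |
| flask | 0.064 M | 0.130 M |  | 20 h |

winter run (percent of the Imd charged)

| time / min | Imd2 / % | Imd / % |
|---|---|---|
| 10.0 | 1.7 | 98.0 |
| 20.0 | 2.4 | 97.0 |
| 30.0 | 4.1 | 95.7 |
| 60.0 | 7.3 | 92.5 |
| 120 | 13.8 | 85.5 |

(readings scatter by 0.5 percentage points)



- equivalents of Ptn to Imd, everything else as given, that leave most Imd2 at 20 h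
- the amount of Imd2 then, in percent of the Imd charged
- the amount of Imd2 with the amounts as given

After 120 min the winter run reads Imd 85.5% and Imd2 13.8%, which together are nearly all of the charge, so I read one Imd2 made per Imd lost, and, since Ptn was not read, I assume one Ptn taken for each. Freezing Ptn at its charge makes the loss of Imd pseudo-first-order, with a winter half-life, read from that last reading and carrying its scatter, of 8.85 h. I assume the rate goes with Ptn, so scaling to this flask's charge gives T = 4.42 h, the frozen half-life of Imd.

In the first instants of this flask Ptn stands at its charge, so T should hold. On this reckoning, after one T in this flask, 0.0320 M of Imd has gone, which takes a quarter of the Ptn charged, and Imd2 stands level with Imd, so what follows Imd2, if anything does, is to be watched from here on; the winter run, at 13.8% of Imd2, says little about it. By 20 h, 4.52 frozen half-lives leave 4.36% of the Imd on this reckoning. If instead Ptn sat at its one-for-one excess of 0.0660 M, the half-life is 8.72 h and 20.4% remains. So, assuming that nothing follows Imd2 and that Ptn goes nowhere else, I reckon Imd2 in this flask at 79.6% to 95.6%.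

The forecast stands lower, at 75% (50% to 90%), with the best 77% at 2.3 equiv (1.4 equiv to 4.5 equiv), holding that “An optimum needs Imd2 to be consumed further”.

The flask gives 36.7% of Imd2 as charged, and 38.8% at 3.04 equiv.

    Imd4 + Ptn ⇌ Lvg + Imd5 (K = 0.0890, k = 1.30 M⁻¹ h⁻¹)
    Imd2 + Ptn ⇌ Lvg + Imd3 (K = 0.250, k = 0.600 M⁻¹ h⁻¹)
    Imd + Ptn ⇌ Lvg + Imd2 (K = 6.30, k = 1.40 M⁻¹ h⁻¹)
    Ptn → Sdp (k = 0.0780 h⁻¹)
    Imd2 ⇌ Sdp2 (K = 0.290, k = 0.0370 h⁻¹)
    Imd3 + Ptn ⇌ Lvg + Imd4 (K = 0.870, k = 3.40 M⁻¹ h⁻¹)
    Lvg + Imd2 → Sdp3 (k = 0.450 M⁻¹ h⁻¹)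

At 2.00 h T predicts Imd 73.1% and the flask holds 73.4%. At 20 h the flask holds 33.9% against the frozen 4.36%, with Ptn at 10% of its charge, below my excess. This flask is not at rest at 20 h: at 200 h its Imd2 has fallen to 11.3%, its Sdp3 has risen from 11.9% to 47.1%, its Imd stands at 38.1%, and its Ptn is down to 0.122% of its charge.

In the neighbour flask with 0.52 M of Ptn, T shortens to 1.11 h, and 20 h of halvings leave hardly any Imd. The computed neighbour keeps 3.5% of its Imd, with Imd2 at 28.7%.

The data were generated by integration with made-up constants; scatter was added.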